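The biflavanone is cut at C4''–C4a'' of unit 2: ring C'' is closed on a preformed biaryl ether, and unit 1 is then grown from the C1' bromide by asymmetric arylation of a chromone. The key step exploits ring A'' of its precursor, whose only free carbon ortho to O1'' is C4a'' (C8'' carries ring B), so an acyl chain hung on O1''–C2'' can close only there and never at C6''. In one operation it forms the C4'' ketone, ring C'' and the 8''-aryl pattern while leaving C2'' untouched. The precursor is an (S)-3-aryloxy-3-(4-acetoxyphenyl)propanoic acid whose aryloxy group is the 2-(2-benzyloxy-5-bromophenyl)-3,5-dimethoxyphenyl unit.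

Key step: step 9

Locants: unit 1 is the 5,7-dihydroxyflavanone (O1, C2–C8a, ring B = C1'–C6'); unit 2 is the 5-hydroxy-7-methoxyflavanone (O1'', C2''–C8a'', ring A'', aryl C1'''–C6'''); the biaryl bond is C3'–C8''; the target is (2S,2''S).
Assumption: the C3'–C8'' axis, flanked by three oxygen substituents and one hydrogen, rotates freely at room temperature, so only C2 and C2'' need to be controlled.

Step 1
Reactants: 1 4-bromo-2-iodophenol
Product: 2 1-(benzyloxy)-4-bromo-2-iodobenzene
Conditions: BnBr, K2CO3, DMF, rt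
Reagents that add atoms: benzyl bromide, BrCc1ccccc1
Why: Williamson ether synthesis, in which the phenoxide displaces bromide from benzyl bromide by SN2 and neither aryl halide is touched, should give a benzyl ether that survives acid and is removed by BCl3 at the end.

Step 2
Reactants: 3 3,5-dimethoxyphenol
Product: 4 1,3-dimethoxy-5-(methoxymethoxy)benzene
Conditions: NaH, DMF, 0 °C; MeOCH2Cl, 0 °C → rt
Reagents that add atoms: chloromethyl methyl ether, COCCl
Why: Williamson-type O-alkylation of the sodium phenoxide with the reactive α-chloro ether should be clean and installs the acetal that acts as the directing group in step 3.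

Step 3
Reactants: 4 1,3-dimethoxy-5-(methoxymethoxy)benzene; 2 1-(benzyloxy)-4-bromo-2-iodobenzene
Product: 7 2-(2-benzyloxy-5-bromophenyl)-3,5-dimethoxy-1-(methoxymethoxy)benzene, via aryllithium 5 (not isolated), via arylzinc chloride 6 (not isolated)
Conditions: n-BuLi, THF, 0 °C; ZnCl2, THF, 0 °C → rt; 2, Pd(PPh3)4 (5 mol%), THF, 50 °C
Reagents that add atoms: none
Why: Directed ortho-metalation followed by Negishi coupling, in which the acetal and a methoxy oxygen jointly guide n-BuLi to the ring carbon between them (the acetal being the stronger director than a methoxy pair), zinc exchange gives a mild nucleophile, and Pd(PPh3)4 inserts into the C–I bond of 2 far faster than into C–Br, so the bromide is kept for step 10.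

Step 4
Reactants: 7 2-(2-benzyloxy-5-bromophenyl)-3,5-dimethoxy-1-(methoxymethoxy)benzene
Product: 8 2-(2-benzyloxy-5-bromophenyl)-3,5-dimethoxyphenol
Conditions: conc. HCl (cat.), MeOH/THF, 50 °C
Reagents that add atoms: none
Why: Acid-catalysed acetal exchange with methanol (methoxymethyl ether cleavage) should free the phenol while the aryl benzyl and methyl ethers and the bromide are inert to dilute acid.

Step 5
Reactants: 9 4-acetoxybenzoic acid
Product: 11 tert-butyl 3-(4-acetoxyphenyl)-3-oxopropanoate, via 4-acetoxybenzoyl chloride 10 (not isolated)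
Conditions: (COCl)2, DMF (cat.), CH2Cl2, 0 °C → rt, evaporate; KO2CCH2CO2t-Bu, MgCl2, Et3N, MeCN, 0 °C → rt; aq. citric acid
Reagents that add atoms: potassium mono-tert-butyl malonate, CC(C)(C)OC(=O)CC(=O)[O-].[K+]
Why: C-acylation of the magnesium enolate of the malonate half ester by the acid chloride followed by decarboxylation (Claisen-type β-keto ester synthesis) should be selective because the acyl chloride is far more electrophilic than the aryl acetate and no nucleophilic amine is present.

Step 6
Reactants: 11 tert-butyl 3-(4-acetoxyphenyl)-3-oxopropanoate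
Product: 12 tert-butyl (3R)-3-(4-acetoxyphenyl)-3-hydroxypropanoate
Conditions: RuCl[(R,R)-TsDPEN](p-cymene) (1 mol%), HCO2H/Et3N (5:2), EtOAc, 30 °C
Reagents that add atoms: none
Why: Noyori–Ikariya asymmetric transfer hydrogenation, in which the ruthenium hydride and ligand N–H of the R,R catalyst deliver hydrogen to the ketone face fixed by the aryl–cymene contact, should set C3 as R (the sense established for aryl ketones and aroylacetates), and the acidic formate medium spares both esters.

Step 7
Reactants: 8 2-(2-benzyloxy-5-bromophenyl)-3,5-dimethoxyphenol; 12 tert-butyl (3R)-3-(4-acetoxyphenyl)-3-hydroxypropanoate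
Product: 13 tert-butyl (3S)-3-(4-acetoxyphenyl)-3-[2-(2-benzyloxy-5-bromophenyl)-3,5-dimethoxyphenoxy]propanoate
Conditions: PPh3, DIAD, toluene, 0 °C → rt
Reagents that add atoms: none
Why: Mitsunobu etherification, in which the phenoxide of 8 displaces the alkoxyphosphonium of 12 by SN2 with inversion, should turn the R carbinol into the S aryl ether that becomes C2'', the acetoxy substituent disfavouring benzylic ionisation and the low temperature limiting dehydration to the cinnamate.

Step 8
Reactants: 13 tert-butyl (3S)-3-(4-acetoxyphenyl)-3-[2-(2-benzyloxy-5-bromophenyl)-3,5-dimethoxyphenoxy]propanoate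
Product: 14 (3S)-3-(4-acetoxyphenyl)-3-[2-(2-benzyloxy-5-bromophenyl)-3,5-dimethoxyphenoxy]propanoic acid
Conditions: CF3CO2H/CH2Cl2 (1:4), 0 °C → rt
Reagents that add atoms: none
Why: Acidolysis of the tert-butyl ester (loss of isobutene from the protonated ester) frees the acid without base, which would expel the aryloxide by E1cB, and tert-butylation of ring A'' is not expected because each of its free carbons lies between two oxygen-bearing carbons.

Step 9
Reactants: 14 (3S)-3-(4-acetoxyphenyl)-3-[2-(2-benzyloxy-5-bromophenyl)-3,5-dimethoxyphenoxy]propanoic acid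
Product: 16 (2S)-2-(4-acetoxyphenyl)-8-(2-benzyloxy-5-bromophenyl)-5,7-dimethoxychroman-4-one, via mixed trifluoroacetic anhydride 15 (not isolated)
Conditions: (CF3CO)2O (2 equiv), CH2Cl2, 0 °C
Reagents that add atoms: none
Why: Trifluoroacetic anhydride converts the acid into mixed anhydride 15, whose acylium carbon (free or as the polarised anhydride) is attacked by C4a'' of ring A'', and loss of the C4a'' proton from the arenium ion restores aromaticity and leaves the C4''–C4a'' bond and the aryl ketone. The closest known reaction type is the intramolecular Friedel–Crafts acylation of 3-aryloxypropanoic acids to chroman-4-ones. Ring C'' closes as a six-membered ring by attack of an arene carbon on the exocyclic C≡O+ unit (6-exo-dig at the acylium carbon, the C4a''–C8a'' bond becoming part of the new ring). No stereocentre is created, and C2'' keeps the S configuration installed by the SN2 inversion of step 7 because none of its bonds is broken. The step needs site selectivity between C4a'' and the equally electron-rich C6'', which the O1''–C2''–C3''–C4'' tether secures because it reaches only a carbon ortho to O1'' and the other ortho carbon, C8'', carries ring B; it also needs the benzylic ether to stay intact, which the 4-acetoxy group (no strong donor para to C2'') and the 0 °C allowed by three oxygen donors on ring A'' should ensure, while the tethered acyl group should close the ring faster than excess anhydride can trifluoroacetylate C6''.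

Step 10
Reactants: 16 (2S)-2-(4-acetoxyphenyl)-8-(2-benzyloxy-5-bromophenyl)-5,7-dimethoxychroman-4-one
Product: 17 (2S)-2-(4-acetoxyphenyl)-8-[2-(benzyloxy)-5-(4,4,5,5-tetramethyl-1,3,2-dioxaborolan-2-yl)phenyl]-5,7-dimethoxychroman-4-one
Conditions: B2pin2, PdCl2(dppf) (5 mol%), KOAc, 1,4-dioxane, 80 °C
Reagents that add atoms: bis(pinacolato)diboron, CC1(C)OB(OC1(C)C)B1OC(C)(C)C(C)(C)O1
Why: Miyaura borylation, in which zerovalent palladium inserts into the C1'–Br bond (the only aryl halide), acetate exchange enables transmetalation with the diboron and reductive elimination gives the aryl boronate, should proceed with a base too weak in aprotic dioxane to enolise the flavanone or cleave the acetate.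

Step 11
Reactants: 17 (2S)-2-(4-acetoxyphenyl)-8-[2-(benzyloxy)-5-(4,4,5,5-tetramethyl-1,3,2-dioxaborolan-2-yl)phenyl]-5,7-dimethoxychroman-4-one
Product: 18 {3-[(2S)-2-(4-acetoxyphenyl)-5,7-dimethoxy-4-oxochroman-8-yl]-4-(benzyloxy)phenyl}boronic acid
Conditions: NaIO4, THF/H2O (4:1), rt; 1 M HCl, rt
Reagents that add atoms: water, O
Why: Hydrolysis of the pinacol boronate is driven by periodate cleavage of the released pinacol to acetone under mildly acidic conditions that leave the acetate, the ethers and C2'' untouched, and it supplies the free boronic acid that transmetalates readily to palladium in step 14.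

Step 12
Reactants: 19 2',4',6'-trihydroxyacetophenone
Product: 20 1-[2,4-bis(benzyloxy)-6-hydroxyphenyl]ethanone
Conditions: BnBr (2.1 equiv), K2CO3, acetone, reflux
Reagents that add atoms: benzyl bromide, BrCc1ccccc1
Why: Williamson benzylation should stop after two ether bonds because the remaining ortho hydroxyl is held in a hydrogen bond to the acetyl carbonyl and is much less nucleophilic.

Step 13
Reactants: 20 1-[2,4-bis(benzyloxy)-6-hydroxyphenyl]ethanone
Product: 22 5,7-bis(benzyloxy)-4H-chromen-4-one, via enaminone 21 (not isolated)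
Conditions: Me2NCH(OMe)2, toluene, 95 °C; conc. HCl, CH2Cl2, 40 °C
Reagents that add atoms: N,N-dimethylformamide dimethyl acetal, COC(OC)N(C)C
Why: Condensation of the methyl ketone with the formamide acetal gives the enaminone, and acid then triggers conjugate addition of the free phenol and loss of dimethylamine (enaminone route to chromones), the acetal supplying the carbon that becomes C2.

Step 14
Reactants: 18 {3-[(2S)-2-(4-acetoxyphenyl)-5,7-dimethoxy-4-oxochroman-8-yl]-4-(benzyloxy)phenyl}boronic acid; 22 5,7-bis(benzyloxy)-4H-chromen-4-one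
Product: 23 (2S)-2-(4-acetoxyphenyl)-8-{2-(benzyloxy)-5-[(2S)-5,7-bis(benzyloxy)-4-oxochroman-2-yl]phenyl}-5,7-dimethoxychroman-4-one
Conditions: Pd(OCOCF3)2 (10 mol%), (R)-t-BuPyOx (12 mol%), NH4PF6 (30 mol%), H2O (5 equiv), ClCH2CH2Cl, 60 °C; 22 (2 equiv)
Reagents that add atoms: none
Why: Palladium-catalysed asymmetric conjugate addition of an arylboronic acid, in which the aryl group passes from boron to the cationic divalent palladium–pyridine-oxazoline complex, adds across C2=C3 of the chromone in the enantiodetermining carbopalladation and the palladium enolate is protonated by water, should set C2 under ligand control, the R ligand being the antipode expected to give 2S (the S ligand leads to the 2R series on simple chromones), while the neutral medium leaves C2'', the acetate and the benzyl ethers alone.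

Step 15
Reactants: 23 (2S)-2-(4-acetoxyphenyl)-8-{2-(benzyloxy)-5-[(2S)-5,7-bis(benzyloxy)-4-oxochroman-2-yl]phenyl}-5,7-dimethoxychroman-4-one
Product: 25 (2S)-8-{5-[(2S)-5,7-dihydroxy-4-oxochroman-2-yl]-2-hydroxyphenyl}-5-hydroxy-2-(4-hydroxyphenyl)-7-methoxychroman-4-one (target CNP0237714.1), via 4'''-O-acetyl biflavanone 24 (not isolated)
Conditions: BCl3 (1 M in CH2Cl2), C6HMe5, CH2Cl2, −78 °C → rt; MeOH, rt
Reagents that add atoms: none
Why: Lewis-acid ether cleavage with BCl3 and pentamethylbenzene as cation trap should remove the three benzyl groups and, through the boron chelate between the C4'' carbonyl and O5'', only the C5'' methyl ether (the unchelated C7'' methyl ether stays), after which the HCl formed on quenching with methanol transesterifies the aryl acetate, all without base so that C2 and C2'' are not opened to chalcones.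

Compound list
1 | 4-bromo-2-iodophenol | Oc1ccc(Br)cc1I | starting material
2 | 1-(benzyloxy)-4-bromo-2-iodobenzene | Brc1ccc(OCc2ccccc2)c(I)c1 | intermediate
3 | 3,5-dimethoxyphenol | COc1cc(O)cc(OC)c1 | starting material
4 | 1,3-dimethoxy-5-(methoxymethoxy)benzene | COCOc1cc(OC)cc(OC)c1 | intermediate
5 | [2,4-dimethoxy-6-(methoxymethoxy)phenyl]lithium | [Li]c1c(OC)cc(OC)cc1OCOC | intermediate
6 | chloro[2,4-dimethoxy-6-(methoxymethoxy)phenyl]zinc | Cl[Zn]c1c(OC)cc(OC)cc1OCOC | intermediate
7 | 2-(2-benzyloxy-5-bromophenyl)-3,5-dimethoxy-1-(methoxymethoxy)benzene | COCOc1cc(OC)cc(OC)c1-c1cc(Br)ccc1OCc1ccccc1 | intermediate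
8 | 2-(2-benzyloxy-5-bromophenyl)-3,5-dimethoxyphenol | Oc1cc(OC)cc(OC)c1-c1cc(Br)ccc1OCc1ccccc1 | intermediate
9 | 4-acetoxybenzoic acid | CC(=O)Oc1ccc(cc1)C(O)=O | starting material
10 | 4-acetoxybenzoyl chloride | CC(=O)Oc1ccc(cc1)C(Cl)=O | intermediate
11 | tert-butyl 3-(4-acetoxyphenyl)-3-oxopropanoate | CC(C)(C)OC(=O)CC(=O)c1ccc(OC(C)=O)cc1 | intermediate
12 | tert-butyl (3R)-3-(4-acetoxyphenyl)-3-hydroxypropanoate | CC(C)(C)OC(=O)C[C@@H](O)c1ccc(OC(C)=O)cc1 | intermediate
13 | tert-butyl (3S)-3-(4-acetoxyphenyl)-3-[2-(2-benzyloxy-5-bromophenyl)-3,5-dimethoxyphenoxy]propanoate | CC(C)(C)OC(=O)C[C@H](Oc1cc(OC)cc(OC)c1-c1cc(Br)ccc1OCc1ccccc1)c1ccc(OC(C)=O)cc1 | intermediate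
14 | (3S)-3-(4-acetoxyphenyl)-3-[2-(2-benzyloxy-5-bromophenyl)-3,5-dimethoxyphenoxy]propanoic acid | OC(=O)C[C@H](Oc1cc(OC)cc(OC)c1-c1cc(Br)ccc1OCc1ccccc1)c1ccc(OC(C)=O)cc1 | intermediate
15 | (3S)-3-(4-acetoxyphenyl)-3-[2-(2-benzyloxy-5-bromophenyl)-3,5-dimethoxyphenoxy]propanoic trifluoroacetic anhydride | O=C(OC(=O)C(F)(F)F)C[C@H](Oc1cc(OC)cc(OC)c1-c1cc(Br)ccc1OCc1ccccc1)c1ccc(OC(C)=O)cc1 | intermediate
16 | (2S)-2-(4-acetoxyphenyl)-8-(2-benzyloxy-5-bromophenyl)-5,7-dimethoxychroman-4-one | COc1cc(OC)c2c(c1-c1cc(Br)ccc1OCc1ccccc1)O[C@H](c1ccc(OC(C)=O)cc1)CC2=O | intermediate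
17 | (2S)-2-(4-acetoxyphenyl)-8-[2-(benzyloxy)-5-(4,4,5,5-tetramethyl-1,3,2-dioxaborolan-2-yl)phenyl]-5,7-dimethoxychroman-4-one | COc1cc(OC)c2c(c1-c1cc(B3OC(C)(C)C(C)(C)O3)ccc1OCc1ccccc1)O[C@H](c1ccc(OC(C)=O)cc1)CC2=O | intermediate
18 | {3-[(2S)-2-(4-acetoxyphenyl)-5,7-dimethoxy-4-oxochroman-8-yl]-4-(benzyloxy)phenyl}boronic acid | COc1cc(OC)c2c(c1-c1cc(B(O)O)ccc1OCc1ccccc1)O[C@H](c1ccc(OC(C)=O)cc1)CC2=O | intermediate
19 | 2',4',6'-trihydroxyacetophenone | CC(=O)c1c(O)cc(O)cc1O | starting material
20 | 1-[2,4-bis(benzyloxy)-6-hydroxyphenyl]ethanone | CC(=O)c1c(O)cc(OCc2ccccc2)cc1OCc1ccccc1 | intermediate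
21 | (E)-1-[2,4-bis(benzyloxy)-6-hydroxyphenyl]-3-(dimethylamino)prop-2-en-1-one | CN(C)/C=C/C(=O)c1c(O)cc(OCc2ccccc2)cc1OCc1ccccc1 | intermediate
22 | 5,7-bis(benzyloxy)-4H-chromen-4-one | O=c1ccoc2cc(OCc3ccccc3)cc(OCc3ccccc3)c12 | intermediate
23 | (2S)-2-(4-acetoxyphenyl)-8-{2-(benzyloxy)-5-[(2S)-5,7-bis(benzyloxy)-4-oxochroman-2-yl]phenyl}-5,7-dimethoxychroman-4-one | COc1cc(OC)c2c(c1-c1cc([C@@H]3CC(=O)c4c(OCc5ccccc5)cc(OCc5ccccc5)cc4O3)ccc1OCc1ccccc1)O[C@H](c1ccc(OC(C)=O)cc1)CC2=O | intermediate
24 | (2S)-2-(4-acetoxyphenyl)-8-{5-[(2S)-5,7-dihydroxy-4-oxochroman-2-yl]-2-hydroxyphenyl}-5-hydroxy-7-methoxychroman-4-one | COc1cc(O)c2c(c1-c1cc([C@@H]3CC(=O)c4c(O)cc(O)cc4O3)ccc1O)O[C@H](c1ccc(OC(C)=O)cc1)CC2=O | intermediate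
25 | (2S)-8-{5-[(2S)-5,7-dihydroxy-4-oxochroman-2-yl]-2-hydroxyphenyl}-5-hydroxy-2-(4-hydroxyphenyl)-7-methoxychroman-4-one (CNP0237714.1) | COc1cc(O)c2c(c1-c1cc([C@@H]3CC(=O)c4c(O)cc(O)cc4O3)ccc1O)O[C@H](c1ccc(O)cc1)CC2=O | target

Total step count: 15.
Longest linear sequence: 10 steps (steps 2, 3, 4, 7, 8, 9, 10, 11, 14, 15, from 3 to 25; the branch from 1 is equally long).

Steps most likely to fail

Step 7 (Mitsunobu etherification). The activated alkoxyphosphonium of 12 may lose a proton from the acidic CH2 next to the ester and collapse to the cinnamate faster than the hindered ortho-aryl phenoxide of 8 attacks, and any benzylic ionisation would erode the inversion. The fallback carries the carboxyl group as a terminal alkene, so that no acidifying carbonyl flanks the carbinol. It sets out from 8 and commercially available 4-acetoxybenzaldehyde. A Keck allylation (allyltributylstannane, Ti(Oi-Pr)4 with the BINOL antipode that delivers the R carbinol, CH2Cl2, −20 °C) would give (1R)-1-(4-acetoxyphenyl)but-3-en-1-ol F1. Mitsunobu coupling of this alcohol with 8 (PPh3, DIAD, toluene, 0 °C) should give, with inversion, 4-[(1S)-1-[2-(2-benzyloxy-5-bromophenyl)-3,5-dimethoxyphenoxy]but-3-en-1-yl]phenyl acetate F2. Lemieux–Johnson cleavage (OsO4, NaIO4, 2,6-lutidine, dioxane/H2O) would give 4-[(1S)-1-[2-(2-benzyloxy-5-bromophenyl)-3,5-dimethoxyphenoxy]-3-oxopropyl]phenyl acetate F3. Pinnick oxidation (NaClO2, NaH2PO4, 2-methyl-2-butene, t-BuOH/H2O) then rejoins the route at 14.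

Step 14 (asymmetric conjugate addition). Carbopalladation of the electron-rich, peri-alkoxylated chromone may be slow enough for protodeboronation of 18 to consume the advanced fragment, and facial discrimination at C2 may be incomplete with so large an aryl group. The fallback gives up catalyst control in favour of separation. It sets out from 18 and 22, which are combined with the more active achiral catalyst Pd(OCOCF3)2/2,2'-bipyridine (ClCH2CH2Cl/H2O, 60 °C). This should give 23 together with its C2 epimer, (2S)-2-(4-acetoxyphenyl)-8-{2-(benzyloxy)-5-[(2R)-5,7-bis(benzyloxy)-4-oxochroman-2-yl]phenyl}-5,7-dimethoxychroman-4-one F4. Because C2'' is already fixed the two are diastereomers and would be separated by preparative chromatography, and the route is rejoined at 23.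

Step 9 (key ring closure). Intermolecular trifluoroacetylation of ring A'' at C6'' by excess anhydride may compete with ring closure, and the trifluoroacetic acid formed may promote ionisation or ring opening at C2'' and so erode its configuration. The fallback replaces the mixed anhydride formed in the flask by an isolated acyl chloride that is closed by a Lewis acid in an aprotic medium. It sets out from 14, which with (COCl)2 and catalytic DMF in CH2Cl2 would give (3S)-3-(4-acetoxyphenyl)-3-[2-(2-benzyloxy-5-bromophenyl)-3,5-dimethoxyphenoxy]propanoyl chloride F5. SnCl4 (1.1 equiv, CH2Cl2, −78 °C) should close this chloride at C4a'' under the same tether control, and the route is rejoined at 16.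

Further compounds
F1 | step 7 | (1R)-1-(4-acetoxyphenyl)but-3-en-1-ol | C=CC[C@@H](O)c1ccc(OC(C)=O)cc1
F2 | step 7 | 4-[(1S)-1-[2-(2-benzyloxy-5-bromophenyl)-3,5-dimethoxyphenoxy]but-3-en-1-yl]phenyl acetate | C=CC[C@H](Oc1cc(OC)cc(OC)c1-c1cc(Br)ccc1OCc1ccccc1)c1ccc(OC(C)=O)cc1
F3 | step 7 | 4-[(1S)-1-[2-(2-benzyloxy-5-bromophenyl)-3,5-dimethoxyphenoxy]-3-oxopropyl]phenyl acetate | O=CC[C@H](Oc1cc(OC)cc(OC)c1-c1cc(Br)ccc1OCc1ccccc1)c1ccc(OC(C)=O)cc1
F4 | step 14 | (2S)-2-(4-acetoxyphenyl)-8-{2-(benzyloxy)-5-[(2R)-5,7-bis(benzyloxy)-4-oxochroman-2-yl]phenyl}-5,7-dimethoxychroman-4-one | COc1cc(OC)c2c(c1-c1cc([C@H]3CC(=O)c4c(OCc5ccccc5)cc(OCc5ccccc5)cc4O3)ccc1OCc1ccccc1)O[C@H](c1ccc(OC(C)=O)cc1)CC2=O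
F5 | step 9 | (3S)-3-(4-acetoxyphenyl)-3-[2-(2-benzyloxy-5-bromophenyl)-3,5-dimethoxyphenoxy]propanoyl chloride | ClC(=O)C[C@H](Oc1cc(OC)cc(OC)c1-c1cc(Br)ccc1OCc1ccccc1)c1ccc(OC(C)=O)cc1
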